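The target is cut where ring A links the two halves: C5–C1' and C4a–C4, plus both C4–O bonds of the ketal (each half numbered as a naphthalene, C1–C8a, primes for the carbinol half). C4a and C5 are neighbours on ring A, and C4 and C1' share the bridging oxygen. A 4-iodo-5-bromoaryl silyl ether (ring A) can therefore act as a 1,2-dianion. Its C5 carbanion adds to the C1' ketone of an enantiopure, silyl-protected epoxy tetralone (ring B), and its C4a carbanion opens maleic anhydride. Acid then closes the five-membered oxacycle and the 1,3-dioxin in the same flask, giving the bicyclic ketal with a Z-acrylic acid arm.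

Key step: step 15

Remarks before the steps

- Numbering: in the target and in 21–26, C1 is the ketone, C2–C3 the epoxide, C4 the ketal carbon, ring A = C4a–C8a (C5 bonded to C1', C7 Cl, C8 OH). C1' is the quaternary carbon on the bridging oxygen, C2'–C3' the epoxide, C4' the carbinol, ring B = C4a'–C8a' (C5' OH, C6' Cl, C8' on the aryl ketal oxygen). Compounds 3–16 carry the locants of their own names; C1 of 14–16 becomes C1'.
- The pseudo-enantiomer of the cinchona-derived ammonium salt is chosen to deliver the (2S,3R)-epoxide 10.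
- Precursor design: O4' and O5' are tied as one di-tert-butylsilylene (DTBS). This keeps an axial silyloxy group off the face of C1' that the aryl nucleophile must use, and the bridge forms without having to tell the two phenols apart.
- The C8' oxygen carries the only acid-labile silyl group (TES), so the aqueous acid that closes the ketal also frees it.
- In 19 iodine sits at the future C5 and bromine at the future C4a, so the order of exchange is built in; the first aryllithium is made and used at –100 °C.
- PMB = 4-methoxybenzyl, TBS = tert-butyldimethylsilyl, TES = triethylsilyl.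

Step 1
Reactants: 1 4-(2,5-dimethoxyphenyl)butanoic acid
Product: 2 4-(4-chloro-2,5-dimethoxyphenyl)butanoic acid
Conditions: SO2Cl2 (1.05 equiv), CH2Cl2, 0 °C → rt
Reagents that add atoms: sulfuryl chloride, ClS(Cl)(=O)=O
Why: Electrophilic aromatic chlorination; the alkyl chain and the C5 methoxy group both direct to C4 of the ring (para to the chain), the usual site of substitution in 2,5-dimethoxyalkylbenzenes.

Step 2
Reactants: 2 4-(4-chloro-2,5-dimethoxyphenyl)butanoic acid
Product: 3 7-chloro-5,8-dimethoxy-1-tetralone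
Conditions: Eaton's reagent (P2O5 in MeSO3H), 40 °C
Reagents that add atoms: none
Why: Intramolecular Friedel–Crafts acylation (Haworth tetralone closure); the acylium ion can reach only the free ortho carbon, which is activated by the neighbouring methoxy group, so the ketone ends up peri to the methoxy group flanked by chlorine.

Step 3
Reactants: 3 7-chloro-5,8-dimethoxy-1-tetralone
Product: 4 7-chloro-5,8-dihydroxy-1-tetralone
Conditions: BBr3 (3 equiv), CH2Cl2, –78 °C → rt; H2O
Reagents that add atoms: none
Why: Lewis-acid cleavage of aryl methyl ethers with BBr3 frees both phenols, so they can be re-protected with groups that can later be removed beside an epoxide.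

Step 4
Reactants: 4 7-chloro-5,8-dihydroxy-1-tetralone
Product: 5 7-chloro-5,8-bis(PMB-oxy)-1-tetralone
Conditions: 4-MeOC6H4CH2Cl (2.5 equiv), K2CO3, Bu4NI (cat.), DMF, 60 °C, under argon
Reagents that add atoms: 4-methoxybenzyl chloride, COc1ccc(CCl)cc1
Why: Williamson ether synthesis; carbonate in warm DMF with iodide catalysis also alkylates the hydrogen-bonded peri phenol, and the PMB ethers tolerate every basic, oxidative and reductive step up to step 11.

Step 5
Reactants: 5 7-chloro-5,8-bis(PMB-oxy)-1-tetralone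
Product: 7 7-chloro-5,8-bis(PMB-oxy)naphthalen-1-ol, via 4H-naphthalen-1-one tautomer 6 (not isolated)
Conditions: LiN(i-Pr)2 (1.1 equiv), THF, –78 °C; PhS(Cl)=N-t-Bu (1.2 equiv), –78 °C; aq NH4Cl
Reagents that add atoms: none
Why: Mukaiyama dehydrogenation; the lithium enolate is sulfinylated at sulfur and loses the sulfenamide at –78 °C, and the resulting 4H-naphthalen-1-one tautomerises to the naphthol.

Step 6
Reactants: 7 7-chloro-5,8-bis(PMB-oxy)naphthalen-1-ol
Product: 9 7-chloro-4,4-dimethoxy-5,8-bis(PMB-oxy)naphthalen-1(4H)-one, via 4-methoxynaphthol 8 (not isolated)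
Conditions: PhI(OAc)2 (2.2 equiv), MeOH, 0 °C → rt
Reagents that add atoms: methanol, CO
Why: Oxidative dearomatisation of a para-unsubstituted 1-naphthol with a hypervalent iodine reagent; two successive oxidations, each followed by attack of methanol at C4, give the p-quinone monoketal whose free ketone lies peri to the chlorine-flanked ether.

Step 7
Reactants: 9 7-chloro-4,4-dimethoxy-5,8-bis(PMB-oxy)naphthalen-1(4H)-one
Product: 10 (2S,3R)-2,3-epoxy ketone monoketal
Conditions: t-BuOOH (70% aq), 0.5 M NaOH, N-benzylquininium or N-benzylquinidinium chloride (10 mol %, the salt that gives (2S,3R)-10, fixed by a two-run screen), toluene, 0 °C → rt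
Reagents that add atoms: tert-butyl hydroperoxide, CC(C)(C)OO
Why: Wynberg-type asymmetric Weitz–Scheffer epoxidation under phase transfer; the tert-butyl peroxide anion, ion-paired with the chiral ammonium cation, adds to one enantiotopic face of the enone and the enolate closes the epoxide, which sets C2 and C3.

Step 8
Reactants: 10 (2S,3R)-2,3-epoxy ketone monoketal
Product: 11 cis-epoxy alcohol (1R,2R,3R)
Conditions: NaBH4, CeCl3·7H2O, MeOH/CH2Cl2, –78 °C
Reagents that add atoms: none
Why: Luche 1,2-reduction; hydride attacks the ketone on the face anti to the adjacent epoxide oxygen (Felkin-type, less hindered), which places the new hydroxyl group cis to the epoxide oxygen.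

Step 9
Reactants: 11 cis-epoxy alcohol (1R,2R,3R)
Product: 12 trans-epoxy 4-nitrobenzoate (1S,2R,3R)
Conditions: 4-O2NC6H4CO2H, PPh3, DIAD, toluene, 0 °C → rt
Reagents that add atoms: 4-nitrobenzoic acid, OC(=O)c1ccc(cc1)[N+](=O)[O-]
Why: Mitsunobu reaction with an acidic carboxylic acid, as used for hindered secondary alcohols; SN2 displacement of the oxyphosphonium group from the face opposite the epoxide inverts C1 and gives the ester trans to the epoxide oxygen.

Step 10
Reactants: 12 trans-epoxy 4-nitrobenzoate (1S,2R,3R)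
Product: 13 trans-epoxy alcohol (1S,2R,3R)
Conditions: K2CO3 (0.2 equiv), MeOH, 0 °C
Reagents that add atoms: none
Why: Base-catalysed transesterification of the activated ester with methanol; catalytic carbonate at 0 °C keeps the alkoxide concentration too low for Payne migration of the trans-epoxy alcohol.

Step 11
Reactants: 13 trans-epoxy alcohol (1S,2R,3R)
Product: 14 (2R,3R,4S)-6-chloro-2,3-epoxy-4,5,8-trihydroxy-1-tetralone
Conditions: TFA/CH2Cl2 (1:9), anisole (20 equiv), H2O (5 equiv), 0 °C
Reagents that add atoms: water, O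
Why: Acidolysis; dilute TFA ionises both PMB ethers (cation trapped by anisole) and hydrolyses the benzylic dimethyl ketal, while the epoxide, flanked by a carbonyl carbon and a carbinol carbon, resists acid opening.

Step 12
Reactants: 14 (2R,3R,4S)-6-chloro-2,3-epoxy-4,5,8-trihydroxy-1-tetralone
Product: 16 fragment 1: 4,5-O-DTBS-8-O-TES epoxy tetralone (2R,3S,4S), via silylene phenol 15 (not isolated)
Conditions: t-Bu2Si(OTf)2 (1.05 equiv), 2,6-lutidine, CH2Cl2, –40 → 0 °C; then TESOTf (1.3 equiv), 0 °C
Reagents that add atoms: di-tert-butylsilyl bis(trifluoromethanesulfonate), CC(C)(C)[Si](OS(=O)(=O)C(F)(F)F)(OS(=O)(=O)C(F)(F)F)C(C)(C)C; triethylsilyl trifluoromethanesulfonate, CC[Si](CC)(CC)OS(=O)(=O)C(F)(F)F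
Why: Silylation with silyl triflates; the ditriflate bridges the benzylic alcohol and the ortho phenol as a six-membered silylene (second Si–O bond formed intramolecularly), and the hydrogen-bonded peri phenol, the least nucleophilic hydroxyl group, is capped last by TESOTf.

Step 13
Reactants: 17 5-bromo-2-chlorophenol
Product: 18 5-bromo-2-chloro-4-iodophenol
Conditions: NIS (1.05 equiv), TsOH·H2O (10 mol %), MeCN, rt
Reagents that add atoms: N-iodosuccinimide, O=C1CCC(=O)N1I
Why: Electrophilic aromatic iodination goes para to the hydroxyl group, because the only free ortho position lies between OH and Br and is more hindered.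

Step 14
Reactants: 18 5-bromo-2-chloro-4-iodophenol
Product: 19 fragment 2: tert-butyl(5-bromo-2-chloro-4-iodophenoxy)dimethylsilane
Conditions: TBSCl, imidazole, DMF, rt
Reagents that add atoms: tert-butyldimethylsilyl chloride, CC(C)(C)[Si](C)(C)Cl
Why: Standard silylation of a phenol with a silyl chloride and imidazole.

Step 15
Reactants: 16 fragment 1: 4,5-O-DTBS-8-O-TES epoxy tetralone; 19 fragment 2: tert-butyl(5-bromo-2-chloro-4-iodophenoxy)dimethylsilane; 20 maleic anhydride
Product: 23 bicyclic ketal Z-acrylic acid, via lithium alkoxide adduct 21 (not isolated), via dilithium lactolate 22 (not isolated)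
Conditions: 19 (1.15 equiv), t-BuLi (2.3 equiv), Et2O, –100 °C; 16, –100 → –78 °C; t-BuLi (2.2 equiv), –78 °C; cannula into 20 (3 equiv), THF, –78 °C; 1 M HCl, 0 °C → rt
Reagents that add atoms: none
Why: Iodine–lithium exchange, far faster than bromine–lithium exchange, gives the C5 aryllithium, which at –100 °C does not lose LiBr to an aryne and adds to the C1' ketone of 16; bromine–lithium exchange beside the new alkoxide then gives the C4a aryllithium, which opens maleic anhydride to a Z keto carboxylate. The closest known reaction type is the use of 1,2-dihaloarenes as 1,2-dianion equivalents by sequential halogen–lithium exchange, with ketone addition followed by acylation with a cyclic anhydride. The C1' alkoxide closes the five-membered oxacycle on the new ketone at once (5-exo-trig; the lactolate also blocks a second addition), and aqueous acid hydrolyses the aryl TES ether and lets the C8' phenol close the 1,3-dioxin on the C4 oxocarbenium ion (6-endo-trig) under thermodynamic control. C1' is set by attack anti to the C2'–C3' epoxide oxygen, on the face that the silylene keeps free of an axial silyloxy group, and C4 follows from C1' because both ketal oxygens must span the rigid 2,8-dioxabicyclo[3.2.1]octane. The step needs exchange of iodine before bromine (built into 19: I at the future C5, Br at the future C4a), 1,2- instead of conjugate or double addition to the anhydride (hard aryllithium, –78 °C, inverse addition into excess 20) and a Z arm (fixed by the ring of 20).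

Step 16
Reactants: 23 bicyclic ketal Z-acrylic acid
Product: 24 bicyclic ketal enone (C1 ketone, C2=C3)
Conditions: (CF3CO)2O (3 equiv), CH2Cl2, 0 °C → rt; aq NaHCO3
Reagents that add atoms: none
Why: Intramolecular Friedel–Crafts acylation through the mixed trifluoroacetic anhydride; the Z geometry holds the acyl carbon over C8a, the only free ring A carbon within reach and ortho to the silyloxy group, and six-membered ring closure gives the enone.

Step 17
Reactants: 24 bicyclic ketal enone (C1 ketone, C2=C3)
Product: 25 bis-epoxide, silyl-protected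
Conditions: t-BuOOH (decane), DBU, CH2Cl2, 0 °C
Reagents that add atoms: tert-butyl hydroperoxide, CC(C)(C)OO
Why: Weitz–Scheffer nucleophilic epoxidation; tert-butyl peroxide adds to C3 on the face of the bridging oxygen, because the opposite face is screened by the aryl ketal oxygen and the C7'–H edge of ring B, and the enolate closes the epoxide on the same face, which sets C2 and C3.

Step 18
Reactants: 25 bis-epoxide, silyl-protected
Product: 26 target
Conditions: HF·pyridine, pyridine, THF, 0 °C → rt
Reagents that add atoms: none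
Why: Fluoride-mediated cleavage of Si–O bonds; pyridine-buffered HF removes the aryl TBS ether and the silylene without forming a free alkoxide beside the epoxides.

Compound list

1 | 4-(2,5-dimethoxyphenyl)butanoic acid | OC(=O)CCCc1cc(OC)ccc1OC | starting material
2 | 4-(4-chloro-2,5-dimethoxyphenyl)butanoic acid | OC(=O)CCCc1cc(OC)c(Cl)cc1OC | intermediate
3 | 7-chloro-5,8-dimethoxy-3,4-dihydronaphthalen-1(2H)-one | O=C1CCCc2c(OC)cc(Cl)c(OC)c12 | intermediate
4 | 7-chloro-5,8-dihydroxy-3,4-dihydronaphthalen-1(2H)-one | O=C1CCCc2c(O)cc(Cl)c(O)c12 | intermediate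
5 | 7-chloro-5,8-bis[(4-methoxybenzyl)oxy]-3,4-dihydronaphthalen-1(2H)-one | O=C1CCCc2c(OCc3ccc(OC)cc3)cc(Cl)c(OCc3ccc(OC)cc3)c12 | intermediate
6 | 7-chloro-5,8-bis[(4-methoxybenzyl)oxy]naphthalen-1(4H)-one (keto tautomer of 7, not isolated) | O=C1C=CCc2c(OCc3ccc(OC)cc3)cc(Cl)c(OCc3ccc(OC)cc3)c12 | intermediate
7 | 7-chloro-5,8-bis[(4-methoxybenzyl)oxy]naphthalen-1-ol | Oc1cccc2c(OCc3ccc(OC)cc3)cc(Cl)c(OCc3ccc(OC)cc3)c12 | intermediate
8 | 7-chloro-4-methoxy-5,8-bis[(4-methoxybenzyl)oxy]naphthalen-1-ol (not isolated) | COc1ccc(O)c2c(OCc3ccc(OC)cc3)c(Cl)cc(OCc3ccc(OC)cc3)c12 | intermediate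
9 | 7-chloro-4,4-dimethoxy-5,8-bis[(4-methoxybenzyl)oxy]naphthalen-1(4H)-one | O=C1C=CC(OC)(OC)c2c(OCc3ccc(OC)cc3)cc(Cl)c(OCc3ccc(OC)cc3)c12 | intermediate
10 | (2S,3R)-7-chloro-2,3-epoxy-4,4-dimethoxy-5,8-bis[(4-methoxybenzyl)oxy]-3,4-dihydronaphthalen-1(2H)-one | COC1(OC)[C@@H]2O[C@@H]2C(=O)c2c(OCc3ccc(OC)cc3)c(Cl)cc(OCc3ccc(OC)cc3)c12 | intermediate
11 | (1R,2R,3R)-7-chloro-2,3-epoxy-4,4-dimethoxy-5,8-bis[(4-methoxybenzyl)oxy]-1,2,3,4-tetrahydronaphthalen-1-ol (OH cis to the epoxide oxygen) | COC1(OC)[C@@H]2O[C@@H]2[C@H](O)c2c(OCc3ccc(OC)cc3)c(Cl)cc(OCc3ccc(OC)cc3)c12 | intermediate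
12 | (1S,2R,3R)-7-chloro-2,3-epoxy-4,4-dimethoxy-5,8-bis[(4-methoxybenzyl)oxy]-1,2,3,4-tetrahydronaphthalen-1-yl 4-nitrobenzoate (ester trans to the epoxide oxygen) | COC1(OC)[C@@H]2O[C@@H]2[C@@H](OC(=O)c3ccc(cc3)[N+](=O)[O-])c2c(OCc3ccc(OC)cc3)c(Cl)cc(OCc3ccc(OC)cc3)c12 | intermediate
13 | (1S,2R,3R)-7-chloro-2,3-epoxy-4,4-dimethoxy-5,8-bis[(4-methoxybenzyl)oxy]-1,2,3,4-tetrahydronaphthalen-1-ol (OH trans to the epoxide oxygen) | COC1(OC)[C@@H]2O[C@@H]2[C@@H](O)c2c(OCc3ccc(OC)cc3)c(Cl)cc(OCc3ccc(OC)cc3)c12 | intermediate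
14 | (2R,3R,4S)-6-chloro-2,3-epoxy-4,5,8-trihydroxy-3,4-dihydronaphthalen-1(2H)-one (4-OH trans to the epoxide oxygen) | O=C1[C@@H]2O[C@@H]2[C@@H](O)c2c(O)c(Cl)cc(O)c12 | intermediate
15 | (2R,3S,4S)-6-chloro-4,5-[(di-tert-butylsilanediyl)bis(oxy)]-2,3-epoxy-8-hydroxy-3,4-dihydronaphthalen-1(2H)-one (not isolated) | O=C1[C@@H]2O[C@@H]2[C@H]3O[Si](C(C)(C)C)(C(C)(C)C)Oc4c(Cl)cc(O)c1c34 | intermediate
16 | fragment 1: (2R,3S,4S)-6-chloro-4,5-[(di-tert-butylsilanediyl)bis(oxy)]-2,3-epoxy-8-[(triethylsilyl)oxy]-3,4-dihydronaphthalen-1(2H)-one | O=C1[C@@H]2O[C@@H]2[C@H]3O[Si](C(C)(C)C)(C(C)(C)C)Oc4c(Cl)cc(O[Si](CC)(CC)CC)c1c34 | intermediate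
17 | 5-bromo-2-chlorophenol | Oc1cc(Br)ccc1Cl | starting material
18 | 5-bromo-2-chloro-4-iodophenol | Oc1cc(Br)c(I)cc1Cl | intermediate
19 | fragment 2: tert-butyl(5-bromo-2-chloro-4-iodophenoxy)dimethylsilane | CC(C)(C)[Si](C)(C)Oc1cc(Br)c(I)cc1Cl | intermediate
20 | fragment 3: maleic anhydride | O=C1OC(=O)C=C1 | starting material
21 | lithium alkoxide of the C1' adduct: C1' bears the 2-bromo-5-chloro-4-(TBS-oxy)phenyl group anti and the O–Li group syn to the epoxide oxygen (not isolated) | [Li]O[C@]1(c2cc(Cl)c(O[Si](C)(C)C(C)(C)C)cc2Br)[C@@H]2O[C@@H]2[C@H]3O[Si](C(C)(C)C)(C(C)(C)C)Oc4c(Cl)cc(O[Si](CC)(CC)CC)c1c34 | intermediate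
22 | dilithium lactolate carboxylate: five-membered lactol at C4 (configuration at C4 not fixed) carrying the Z-acrylate arm, C8' still OTES (not isolated) | [Li]OC1(/C=C\C(=O)O[Li])O[C@]2(c3cc(Cl)c(O[Si](C)(C)C(C)(C)C)cc13)[C@@H]4O[C@@H]4[C@H]5O[Si](C(C)(C)C)(C(C)(C)C)Oc6c(Cl)cc(O[Si](CC)(CC)CC)c2c56 | intermediate
23 | (Z)-3-substituted acrylic acid on C4 of the bicyclic ketal: C4 bonded to C4a, the bridging oxygen (to C1') and the aryl oxygen (to C8'); ring A 7-Cl, 8-OTBS, C8a–H; ring B 6'-Cl, O4'/O5' di-tert-butylsilylene, 2',3'-epoxide; C1', C2', C3', C4', C4 configured as in 26 | c1c(O[Si](C)(C)C(C)(C)C)c(Cl)cc3c1[C@@]2(Oc4cc(Cl)c(O[Si]6(C(C)(C)C)C(C)(C)C)c5c4[C@]3(O2)[C@@H]2O[C@@H]2[C@H]5O6)/C=C\C(O)=O | intermediate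
24 | enone: C1 ketone on C8a, C2=C3, otherwise as 23 | O=C1c2c(O[Si](C)(C)C(C)(C)C)c(Cl)cc3c2[C@@]2(Oc4cc(Cl)c(O[Si]6(C(C)(C)C)C(C)(C)C)c5c4[C@]3(O2)[C@@H]2O[C@@H]2[C@H]5O6)C=C1 | intermediate
25 | 2,3-epoxide of 24, epoxide oxygen on the face of the bridging oxygen | O=C1c2c(O[Si](C)(C)C(C)(C)C)c(Cl)cc3c2[C@@]2(Oc4cc(Cl)c(O[Si]6(C(C)(C)C)C(C)(C)C)c5c4[C@]3(O2)[C@@H]2O[C@@H]2[C@H]5O6)[C@@H]2O[C@H]12 | intermediate
26 | CNP0289684.3: 7,6'-dichloro-8,4',5'-trihydroxy bis-epoxy bicyclic ketal ketone; C1'–O(bridge) syn and C4'–OH trans to the 2',3'-epoxide oxygen; 2,3-epoxide on the face of the bridging oxygen | O=C1c2c(O)c(Cl)cc3c2[C@@]2(Oc4cc(Cl)c(O)c5c4[C@]3(O2)[C@@H]2O[C@@H]2[C@H]5O)[C@@H]2O[C@H]12 | target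

Total step count: 18. Longest linear sequence: 16 steps (steps 1–12 and 15–18).

Steps most likely to fail

Step 15 (key step). Several processes could go wrong:
- The ortho-bromoaryllithium may lose LiBr (aryne formation) before it meets the ketone.
- The TES group may shift from the C8' oxygen to the new alkoxide, which would leave the acylated ketone without its lactolate protection.
- The C4a aryllithium may add in a conjugate fashion or twice to the anhydride.
- The carboxyl group may compete with the phenol for the C4 oxocarbenium ion during acid closure.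

Fallback, setting out from 16 and 19 and returning at 23: the carbon that becomes C4 is brought in as carbon dioxide and the three-carbon arm as an acetylide, in separate operations. Iodine–magnesium exchange of 19 (i-PrMgCl·LiCl, THF, –40 °C) gives an arylmagnesium chloride that is stable toward aryne formation and adds to 16 anti to the epoxide to give the bromo carbinol F1. Treatment with t-BuLi (3.1 equiv, –78 °C), carboxylation with CO2 and acidification (1 M HCl, which also removes the TES ether) give the spiro phthalide phenol F2. Lithium tert-butyl propiolate (tert-butyl propiolate, LiN(SiMe3)2, 2.2 equiv, –78 °C) adds once to the lactone carbonyl, and camphorsulfonic acid in CH2Cl2 closes the lactol with the C8' phenol to the bicyclic ketal ynoate F3, where no carboxyl group can compete. Semi-hydrogenation (H2, Pd/CaCO3 poisoned with Pb(OAc)2, quinoline) gives the Z tert-butyl enoate F4, and TFA in CH2Cl2 at 0 °C cleaves the ester to 23.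

Step 16. The risk lies in acid-promoted opening of the bicyclic ketal with the carboxyl group closing onto C4, loss of the ring A silyl ether, or too low nucleophilicity of C8a toward the mixed anhydride.

Fallback, setting out from 23 and returning at 24: the bond C1–C8a is made with reversed polarity. K2CO3 in MeOH at 0 °C cleaves only the aryl TBS ether and gives the ring A phenol acid F5. NIS iodinates the only free position ortho to that phenol (C8a) to give the iodo phenol acid F6. TBSCl and imidazole, followed by aqueous work-up that hydrolyses the silyl ester, restore the silyl ether in the iodo acid F7. Treatment with t-BuLi (3.1 equiv, THF, –78 °C) deprotonates the acid, exchanges iodine for lithium and lets the C8a aryllithium add to the lithium carboxylate (Parham-type cyclisation), which gives 24 on work-up.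

Step 9. The risk is slow displacement at the hindered benzylic carbinol beside the peri ether, or ionisation in place of SN2 with loss of configuration.

Fallback, setting out from 10 and returning at 13: reagent-controlled reduction replaces reduction plus inversion. Ketone 10 is reduced with BH3·SMe2 and (S)-2-methyl-CBS-oxazaborolidine (20 mol %, THF, –20 °C). The catalyst, which treats the aryl group as the large substituent as in 1-tetralone, delivers hydride to the face syn to the epoxide and gives 13 directly. This detour makes no compound outside the list (F0).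

Further compounds
F1 | step 15 | bromo carbinol: tertiary alcohol at C1' of the adduct of the 2-bromo-5-chloro-4-(TBS-oxy)phenyl group and 16, aryl group anti to the epoxide oxygen | O[C@]1(c2cc(Cl)c(O[Si](C)(C)C(C)(C)C)cc2Br)[C@@H]2O[C@@H]2[C@H]3O[Si](C(C)(C)C)(C(C)(C)C)Oc4c(Cl)cc(O[Si](CC)(CC)CC)c1c34
F2 | step 15 | spiro phthalide phenol: C4 as lactone carbonyl on C4a, lactone oxygen on C1', C8' OH free | O=C1O[C@]2(c3cc(Cl)c(O[Si](C)(C)C(C)(C)C)cc13)[C@@H]4O[C@@H]4[C@H]5O[Si](C(C)(C)C)(C(C)(C)C)Oc6c(Cl)cc(O)c2c56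
F3 | step 15 | bicyclic ketal tert-butyl ynoate: C4 bearing C≡C–CO2t-Bu | c1c(O[Si](C)(C)C(C)(C)C)c(Cl)cc3c1[C@@]2(Oc4cc(Cl)c(O[Si]6(C(C)(C)C)C(C)(C)C)c5c4[C@]3(O2)[C@@H]2O[C@@H]2[C@H]5O6)C#CC(=O)OC(C)(C)C
F4 | step 15 | tert-butyl ester of 23 (Z-enoate) | c1c(O[Si](C)(C)C(C)(C)C)c(Cl)cc3c1[C@@]2(Oc4cc(Cl)c(O[Si]6(C(C)(C)C)C(C)(C)C)c5c4[C@]3(O2)[C@@H]2O[C@@H]2[C@H]5O6)/C=C\C(=O)OC(C)(C)C
F5 | step 16 | ring A phenol acid: 23 with free C8 OH | c1c(O)c(Cl)cc3c1[C@@]2(Oc4cc(Cl)c(O[Si]6(C(C)(C)C)C(C)(C)C)c5c4[C@]3(O2)[C@@H]2O[C@@H]2[C@H]5O6)/C=C\C(O)=O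
F6 | step 16 | C8a-iodo phenol acid | Ic1c(O)c(Cl)cc3c1[C@@]2(Oc4cc(Cl)c(O[Si]6(C(C)(C)C)C(C)(C)C)c5c4[C@]3(O2)[C@@H]2O[C@@H]2[C@H]5O6)/C=C\C(O)=O
F7 | step 16 | C8a-iodo acid with C8 OTBS | Ic1c(O[Si](C)(C)C(C)(C)C)c(Cl)cc3c1[C@@]2(Oc4cc(Cl)c(O[Si]6(C(C)(C)C)C(C)(C)C)c5c4[C@]3(O2)[C@@H]2O[C@@H]2[C@H]5O6)/C=C\C(O)=O
F0 | step 9 | none | none
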